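If the share of X turned into Q after a given time hardly changes with the amount of X charged, a flask can be reckoned by counting turnovers, and that was the proposal before the meeting on these flasks.

| flask | X | Z | remark | time |
|---|---|---|---|---|
| east | 0.0075 M | 3.4 mM (held) | run made earlier |  |
| south-east | 0.041 M | 3.4 mM (held) | run made earlier |  |
| green | 0.012 M | 3.4 mM (held) |  | 8.0 min |
| violet | 0.050 M | 3.4 mM (held) |  | 30 min |

| east: time / min | east: Q / % | south-east: time / min | south-east: Q / % |
|---|---|---|---|
| 2.00 | 2.5 | 4.00 | 7.2 |
| 5.00 | 9.5 | 8.00 | 13.2 |
| 10.0 | 19.1 | 12.0 | 20.9 |
| 15.0 | 28.0 | 15.0 | 25.4 |
| 20.0 | 35.5 | 20.0 | 34.1 |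

(standard deviation of a reading: 0.5 percentage points)

- the flask that ends with the higher amount of Q, in percent of the X charged, or "neither" when 2 percentage points or less lies between them (green / violet / neither)
- final Q, as a percentage of the X charged, in green
- final Q, as a percentage of the X charged, in violet

- the earlier runs were read with a standard deviation of 0.5 percentage points
- at the start none of Z is in solution
- a reading or a percentage of Q counts all its forms, free or not

The first speaker noted that at 20.0 min the east run stood at 35.5 % and the south-east run at 34.1 %, although south-east started with 5.47 times the cX, so she treated the loss of X under held Z as pseudo-first-order. She proposed to carry the turnover rate, the number of turnovers per minute, one turnover being the stretch in which the remaining X falls by the factor e. Between the second and last readings of east she read 0.0226 min⁻¹, and between the first and last readings of south-east she read 0.0214 min⁻¹, the second lower than the first on these two spans, though both carry the scatter of the readings.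

The second speaker recalled that none of Z is in solution at the start and read from east a delay of 0.579 min, after which the count begins.

The secretary's own reckoning gave green, with the east rate, 0.168 turnovers, hence 15.4 %, and violet, with the south-east rate, 0.629 turnovers, hence 46.7 %.

The forecast, read out next, gave green 15.2 % (13.8 % to 16.5 %) and violet 46 % (41 % to 49 %), with the words “Violet ends with the higher percentage, because it runs much longer”; the secretary's violet is higher than this by 0.70 percentage points, inside its range.

The flasks give green 15.4 % and violet 45.3 %, so violet ends higher than green, under this scheme:

    X + G → Q (k = 0.134 L mol⁻¹ s⁻¹)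
    G ⇌ J (K = 280, k = 0.00652 s⁻¹)
    Z ⇌ G, rate k3*(csat - [G]) (kL = 0.0333 s⁻¹)
    E ⇌ Q, rate k4*(cs4 - [Q]) while solid is left; crystals form when [Q] > cs4 (solubility = 2.40 mM, k = 0.0108 s⁻¹)

Neither flask has come to rest, for green still holds 85 % of its charge as X and violet 55 %. Counted on at the same rate, green reaches 1.79 turnovers at 80.0 min, which gives 83.4 % against the simulated 83.5 %. Violet reaches 6.41 turnovers at 300 min, which gives 99.8 % against the simulated 99.9 %. Ten times the time also changes the form of the product, since violet's Q at 300 min includes 95.1 % as the crystals E, up from 38.6 % at 30.0 min.

The runs were generated by integration with constants of no real substance, and the scatter is random.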